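Target cannot all stay target: at rest, step 1 holds 1.4 isomer of the product per target. Before the next run I therefore had to choose which of these set-ups to repeat.

| flask | substrate | remark | time |
|---|---|---|---|
| Sunday's | 0.10 M | one stirred flow tank at steady state, fed with the mixture as stated, mean residence time 250 min |  |
| Wednesday's | 0.10 M | one stirred flow tank at steady state, fed with the mixture as stated, mean residence time 25 min |  |
| Thursday's | 0.10 M | everything together in a closed stirred flask, run for 25 min | 25 min |
| Tuesday's | 0.10 M | plug flow through a tube for 25 min, no back-mixing | 25 min |

    target ⇌ isomer of the product (K1 = 1.4, k1 = 9.3 × 10⁻⁴ s⁻¹)
    substrate ⇌ dormant form (K2 = 13, k2 = 0.0029 s⁻¹)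
    substrate ⇌ target + by-product (K3 = 0.50 M, k3 = 0.012 s⁻¹)

- the stated concentrations are those of everything mixed, before any reaction; amounts are the same in each set-up
- run time (Thursday's): 25 min

- the set-up with the highest amount of target at the outlet or at the end, in percent of the substrate put in ("none" if the first two lie within 2 percentage points) (Sunday's / Wednesday's / Thursday's / Tuesday's / none)
- amount of target at the outlet or at the end, in percent of the substrate put in, Sunday's
- amount of target at the outlet or at the end, in percent of the substrate put in, Wednesday's
- amount of target at the outlet or at the end, in percent of the substrate put in, Thursday's
- amount of target at the outlet or at the end, in percent of the substrate put in, Tuesday's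

I asked first for the end state. Call target plus isomer of the product the pair. At rest, step 1 leaves target as 41.7% of the pair. Each member of the pair arrives with one by-product, and with steps 2 and 3 also at rest, the pair stands at 59.2% of the charge.

Then I asked how fast that split is approached. The measure is the pair clock, the relaxation time of step 1: one over the sum of its forward and back rate constants, 10.5 min. Substrate's half-life by the forward rate of step 3 alone is 0.96 min, shorter than the clock, so I started the pair as pure target.

The excess of target's share over its end value then shrinks by exp(−t/T) in Thursday's flask and Tuesday's tube, whose contents share one age. In a tank, where ages are mixed, the excess is divided by one plus τ/T. That gave shares of 47.0% for Thursday's and Tuesday's, 58.9% for Wednesday's and 44.0% for Sunday's. With the pair at its end value, my target figures were 27.8% for Thursday's and Tuesday's, 34.9% for Wednesday's and 26.0% for Sunday's, so I would repeat Wednesday's.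

The forecast also named Wednesday's, with 26.7% for Sunday's, 37.8% for Wednesday's, 33% for Thursday's and 33% for Tuesday's. Its ground was “its mixture of ages holds the slow drains back more than the closed flask does”. My own figures stand below these.

The simulation gives Wednesday's as best, with 26.7% for Sunday's, 37.8% for Wednesday's, 29.9% for Thursday's and 29.9% for Tuesday's.

Step 1 is the largest single effect on target in Wednesday's tank: with that step taken away both ways, target there rises from 37.8% to 57.8%. The pair is 64.2% of the charge in Wednesday's tank and 64.9% in Thursday's flask, while target's share is 58.9% against 46.1%. On the pair clock, Thursday's flask keeps 0.0915 of the excess and Wednesday's tank 0.295.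

For Thursday's flask read at 15 min, the clock gives a share of 55.6%. With the pair held at Thursday's 64.9%, that means 36.1% target. The computed flask holds 37.3%.

The rate constants are assumed, and the outcome is calculated.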